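I begin with the easy step of multiplying each percentage by its charge, which turns the readings into c(target) in mM, idle adduct counted.

| flask | solid substrate | remark | time |
|---|---|---|---|
| summer | 2.5 mM | run made earlier |  |
| spring | 6.9 mM | run made earlier |  |
| autumn | 17 mM | run made earlier |  |
| elm | 2.0 mM |  | 5.0 h |
| alder | 6.0 mM |  | 5.0 h |
| cedar | 20 mM |  | 5.0 h |

| run | time / h | target / % |
|---|---|---|
| summer | 0.250 | 3.4 |
| summer | 0.500 | 10.9 |
| summer | 1.00 | 30.4 |
| summer | 2.00 | 55.7 |
| summer | 4.00 | 55.7 |
| spring | 0.333 | 1.1 |
| spring | 0.833 | 8.7 |
| spring | 1.50 | 19.7 |
| spring | 2.50 | 34.6 |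
| spring | 4.00 | 54.1 |
| autumn | 0.667 | 2.1 |
| autumn | 1.33 | 6.9 |
| autumn | 2.00 | 10.8 |
| autumn | 3.00 | 17.6 |
| autumn | 4.00 | 23.0 |

(readings scatter by 0.5 percentage points)

- a species is counted by the solid substrate in it: one idle adduct counts as two
- amounts and yields of target count idle adduct too
- given per volume of solution although it is solid: solid substrate
- steps thought possible: starting material + target <-> idle adduct; solid substrate <-> starting material; starting material <-> isomer of the product; target <-> isomer of the product; target -> over-reaction product; starting material <-> target
- at the start none of the solid substrate is in solution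
- in an amount of target, one idle adduct counts as one target
- the concentration of target that is asked is that of its free form alone
- "hardly changes" means that all values lie within two and a half points (for a concentration: within two and a half percent of the largest)

- [target] (only what is free in solution) at the end for elm, alder, cedar, in this order
- how the row runs (falls all the way / falls, then rises / hardly changes / rises all the way / rises, then falls)

At 2.00 h the summer run reads 55.7% and the autumn run 10.8%, which looks like a far poorer flask, yet autumn then holds more target than summer, 1.84 mM against 1.39 mM. At 4.00 h spring and autumn stand close together, at 3.73 mM and 3.91 mM, although their charges differ widely. So at these two times the percentage falls with charge while the mM do not fall, and I carry one quantity, the target supply rate s, the mM of target gained per hour while solid remains, a zero-order supply read from the autumn readings, with their scatter: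

s = 1.04 mM h⁻¹

Summer reads 55.7% at 2.00 h and 55.7% at 4.00 h, so I take that reading as a ceiling on the yield over these hours and estimate the time each flask needs to reach it:

alder: 3.22 h, shorter than 5.0 h, so c(target) = 3.34 mM

elm: likewise, c(target) = 1.11 mM

cedar: 10.7 h, longer than 5.0 h, so I take autumn's last reading plus s for the hour beyond it: c(target) = 4.95 mM

These figures still count adduct, so free target lies somewhat below them. The forecast, holding that “the solid dissolves at a fixed rate”, prints 1.1 mM, 3.3 mM and 4.2 mM for free target, rises all the way.

The flask gives 1.07 mM, 3.09 mM and 4.21 mM, rises all the way.

    starting material + target ⇌ idle adduct, settled at all times (K = 98.0 M⁻¹)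
    solid substrate ⇌ starting material, rate k2*(cs2 - [starting material]) while solid is left; crystals form when [starting material] > cs2 (solubility = 12.0 mM, k = 4.90 × 10⁻⁵ s⁻¹)
    starting material ⇌ isomer of the product (K = 2.40, k = 1.80 × 10⁻⁴ s⁻¹)
    target ⇌ isomer of the product (k = 9.80 × 10⁻⁶ s⁻¹)
    target → over-reaction product (k = 2.80 × 10⁻⁶ s⁻¹)
    starting material ⇌ target (K = 4.20, k = 4.40 × 10⁻⁴ s⁻¹)

Elm holds 2.29% of over-reaction product at the end, and the half-life of its free target by that step alone, 69 h, is long against 5.0 h. Now I use s on cedar, which at 2.50 h holds 2.39 mM of target, adduct counted: s over the remaining 2.50 h adds 2.60 mM, which makes 4.98 mM, and at 5.00 h cedar stands at 24.5% of its charge, adduct counted, 4.89 mM.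

The readings were computed with made-up constants, noise included.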